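**Retrosynthetic overview**
1. The target is traced back to the 7,4′-bis(tri-O-benzylgalloyl) ester of a 3,5,3′-tri-O-benzylcatechin; all nine benzyl groups fall in the last step, and the two ester C–O bonds come from a 7,4′-diol freed from allyl ethers.
2. Ring C is opened at O1–C2: the C8a phenol opens a (2S,3S)-trans-epoxide at C2 with inversion (6-endo).
3. The epoxide is cut at C2–C3: the B-ring benzylsulfonium ylide of a chiral sulfide adds to the A-ring arylacetaldehyde and closes the oxirane.
4. Feature used: C2 is benzylic to the para-oxygenated ring B, C3 is a carbinol carbon one CH2 (C4) away from ring A, and the 2,3-trans relation of catechin is that of a trans-epoxide opened anti at C2 by O1.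
5. Ring order: rings A, B and the galloyl rings are bought; the oxirane forms in step 11 and ring C in step 12.

Key step: step 11

Assumption: the (1S,4S,5S) enantiomer of isothiocineole (commercial, or one step from (S)-limonene and sulfur) is taken as the antipode whose exo-S-benzylsulfonium ylide gives the (2S,3S)-epoxide; if the sense of induction proves opposite, the (1R,4R,5R) antipode is used and nothing else changes.

**Route**

Step 1
Reactants: 1 2,4,6-trihydroxybenzaldehyde
Product: 2 2,6-dihydroxy-4-(prop-2-enyloxy)benzaldehyde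
Conditions: allyl bromide (1.0 equiv), NaHCO3, DMF, rt → 40 °C
Reagents that add atoms: allyl bromide, C=CCBr
Why: Williamson etherification; the 4-OH is para to the formyl group and is the only hydroxyl not hydrogen-bonded to the carbonyl oxygen, so with a weak base and one equivalent of halide it should be alkylated first.

Step 2
Reactants: 2 2,6-dihydroxy-4-(prop-2-enyloxy)benzaldehyde
Product: 3 2-(benzyloxy)-6-hydroxy-4-(prop-2-enyloxy)benzaldehyde
Conditions: BnBr (1.05 equiv), K2CO3, DMF, rt
Reagents that add atoms: benzyl bromide, BrCc1ccccc1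
Why: Williamson etherification; the two ortho hydroxyls are equivalent, and after the first benzylation the remaining one is held in a strong hydrogen bond to the carbonyl and reacts much more slowly, so the reaction should stop at the monoether.

Step 3
Reactants: 3 2-(benzyloxy)-6-hydroxy-4-(prop-2-enyloxy)benzaldehyde
Product: 4 2-(benzyloxy)-4-(prop-2-enyloxy)-6-(triisopropylsilyloxy)benzaldehyde
Conditions: TIPSOTf, 2,6-lutidine, CH2Cl2, 0 °C → rt
Reagents that add atoms: triisopropylsilyl trifluoromethanesulfonate, CC(C)[Si](OS(=O)(=O)C(F)(F)F)(C(C)C)C(C)C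
Why: O-silylation of a chelated phenol with a silyl triflate and a hindered base; the TIPS ether is chosen because it should withstand the bases of steps 4 and 11 and the dilute acid of step 5 and still leave with fluoride.

Step 4
Reactants: 4 2-(benzyloxy)-4-(prop-2-enyloxy)-6-(triisopropylsilyloxy)benzaldehyde
Product: 5 1-(benzyloxy)-2-(2-methoxyethenyl)-5-(prop-2-enyloxy)-3-(triisopropylsilyloxy)benzene (E/Z mixture)
Conditions: MeOCH2PPh3Cl, KHMDS, THF, 0 °C; then 4, 0 °C → rt
Reagents that add atoms: (methoxymethyl)triphenylphosphonium chloride, COC[P+](c1ccccc1)(c1ccccc1)c1ccccc1.[Cl-]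
Why: Wittig methoxymethylenation; the small non-stabilised ylide should add even to this di-ortho-substituted, electron-rich aldehyde, and the alkene geometry does not matter because both isomers hydrolyse to the same aldehyde.

Step 5
Reactants: 5 1-(benzyloxy)-2-(2-methoxyethenyl)-5-(prop-2-enyloxy)-3-(triisopropylsilyloxy)benzene
Product: 6 2-[2-(benzyloxy)-4-(prop-2-enyloxy)-6-(triisopropylsilyloxy)phenyl]acetaldehyde
Conditions: 2 M aq. HCl, THF, 0 °C → rt, under argon; used crude
Reagents that add atoms: water, O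
Why: acid-catalysed enol ether hydrolysis (C-protonation, addition of water to the oxocarbenium ion, loss of methanol); aryl TIPS, benzyl and allyl ethers should be stable to cold dilute acid, and the sensitive aldehyde is carried on without chromatography.

Step 6
Reactants: 7 3,4-dihydroxybenzaldehyde
Product: 8 3-hydroxy-4-(prop-2-enyloxy)benzaldehyde
Conditions: allyl bromide (1.0 equiv), NaHCO3, NaI (cat.), DMF, 40 °C
Reagents that add atoms: allyl bromide, C=CCBr
Why: Williamson etherification; the 4-OH is conjugated with the formyl group and is the more acidic phenol, so the weak base should ionise and alkylate it selectively.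

Step 7
Reactants: 8 3-hydroxy-4-(prop-2-enyloxy)benzaldehyde
Product: 9 3-(benzyloxy)-4-(prop-2-enyloxy)benzaldehyde
Conditions: BnBr, K2CO3, DMF, rt
Reagents that add atoms: benzyl bromide, BrCc1ccccc1
Why: Williamson etherification of the only remaining phenol.

Step 8
Reactants: 9 3-(benzyloxy)-4-(prop-2-enyloxy)benzaldehyde
Product: 10 [3-(benzyloxy)-4-(prop-2-enyloxy)phenyl]methanol
Conditions: NaBH4, MeOH, 0 °C
Reagents that add atoms: none
Why: borohydride reduction of an aryl aldehyde; the ethers and the allyl double bond are inert.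

Step 9
Reactants: 10 [3-(benzyloxy)-4-(prop-2-enyloxy)phenyl]methanol
Product: 11 2-(benzyloxy)-4-(bromomethyl)-1-(prop-2-enyloxy)benzene
Conditions: PBr3, Et2O, 0 °C; used without storage
Reagents that add atoms: phosphorus tribromide, BrP(Br)Br
Why: conversion of a benzylic alcohol into the bromide through its phosphite ester (SN2 by bromide); the electron-rich bromide is labile and should be used directly.

Step 10
Reactants: 11 2-(benzyloxy)-4-(bromomethyl)-1-(prop-2-enyloxy)benzene; 12 (1S,4S,5S)-4,7,7-trimethyl-6-thiabicyclo[3.2.1]octane (isothiocineole)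
Product: 13 (1S,4S,5S)-6-{[3-(benzyloxy)-4-(prop-2-enyloxy)phenyl]methyl}-4,7,7-trimethyl-6-thiabicyclo[3.2.1]octan-6-ium trifluoromethanesulfonate (benzyl group exo on sulfur)
Conditions: LiOTf (5 equiv), CH2Cl2/H2O (1:1), rt
Reagents that add atoms: lithium trifluoromethanesulfonate, [Li+].[O-]S(=O)(=O)C(F)(F)F
Why: SN2 S-alkylation of the sulfide; exchange of bromide for the non-nucleophilic triflate in the two-phase system should stop the reverse dealkylation, and attack through the less hindered exo lone pair should give one configuration at sulfur.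

Step 11
Reactants: 13 (1S,4S,5S)-6-{[3-(benzyloxy)-4-(prop-2-enyloxy)phenyl]methyl}-4,7,7-trimethyl-6-thiabicyclo[3.2.1]octan-6-ium trifluoromethanesulfonate; 6 2-[2-(benzyloxy)-4-(prop-2-enyloxy)-6-(triisopropylsilyloxy)phenyl]acetaldehyde
Product: 15 (2S,3S)-2-[3-(benzyloxy)-4-(prop-2-enyloxy)phenyl]-3-{[2-(benzyloxy)-4-(prop-2-enyloxy)-6-(triisopropylsilyloxy)phenyl]methyl}oxirane, via benzylic sulfonium ylide 14 (not isolated)
Conditions: 13 (1.2 equiv), KHMDS (1.1 equiv), THF, −78 °C, 15 min; then 6 added slowly, −78 → −30 °C; sulfide 12 recovered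
Reagents that add atoms: none
Why: KHMDS removes a benzylic proton of 13 to give the semi-stabilised ylide 14, whose carbon adds to the carbonyl of 6 to form an anti betaine; rotation about the new C2–C3 bond places O− anti to S+ and the alkoxide displaces the sulfide. This is an asymmetric Corey–Chaykovsky epoxidation, the closest known type being the epoxidation of aliphatic and aromatic aldehydes with benzylsulfonium salts of isothiocineole. The oxirane is the only ring closed, by intramolecular SN2 (3-exo-tet) with inversion at the sulfonium carbon. C2 (the ylide carbon) is controlled by the sulfide, which has one configuration at sulfur, holds the ylide in one conformation and shields one of its faces with the gem-dimethyl bridge; C3 (the aldehyde carbon) follows from the anti mode of addition, since the syn betaine should revert to ylide and aldehyde faster than it closes, so the trans-epoxide results. The step needs trans selectivity, enantioselectivity and carbonyl addition in preference to α-deprotonation of the aldehyde. The first two rest on the sulfide; the third rests on the amide base being consumed before the aldehyde arrives at −78 °C and on the two ortho substituents of 6, which twist the ring out of conjugation with the enolate and so lower the α-acidity.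

Step 12
Reactants: 15 (2S,3S)-2-[3-(benzyloxy)-4-(prop-2-enyloxy)phenyl]-3-{[2-(benzyloxy)-4-(prop-2-enyloxy)-6-(triisopropylsilyloxy)phenyl]methyl}oxirane
Product: 17 (2R,3S)-5-(benzyloxy)-2-[3-(benzyloxy)-4-(prop-2-enyloxy)phenyl]-7-(prop-2-enyloxy)-3,4-dihydro-2H-chromen-3-ol, via free phenol epoxide 16 (not isolated)
Conditions: TBAF/AcOH (1:1), THF, 0 °C; short aqueous wash, solvent exchange; then CSA (0.1 equiv), CH2Cl2, −20 → 0 °C
Reagents that add atoms: none
Why: buffered fluoride cleaves the aryl silyl ether and leaves the phenol un-ionised, which should suppress 5-exo attack of a phenoxide at C3; CSA then activates the epoxide and O1 attacks benzylic C2, whose C–O bond is loosened by the 4′-allyloxy group, anti to the leaving oxygen (6-endo epoxide opening with inversion), so C2 becomes R while C3 keeps its S configuration and the 2,3-trans flavan-3-ol results.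

Step 13
Reactants: 17 (2R,3S)-5-(benzyloxy)-2-[3-(benzyloxy)-4-(prop-2-enyloxy)phenyl]-7-(prop-2-enyloxy)-3,4-dihydro-2H-chromen-3-ol
Product: 18 (2R,3S)-3,5-bis(benzyloxy)-2-[3-(benzyloxy)-4-(prop-2-enyloxy)phenyl]-7-(prop-2-enyloxy)-3,4-dihydro-2H-chromene
Conditions: NaH, BnBr, Bu4NI (cat.), DMF, 0 °C → rt
Reagents that add atoms: benzyl bromide, BrCc1ccccc1
Why: Williamson etherification of the secondary alkoxide; with every phenol capped there is no quinone-methide pathway for epimerisation at C2, and the 3-O-benzyl group keeps the alcohol out of the later acylation and leaves in the final hydrogenolysis.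

Step 14
Reactants: 18 (2R,3S)-3,5-bis(benzyloxy)-2-[3-(benzyloxy)-4-(prop-2-enyloxy)phenyl]-7-(prop-2-enyloxy)-3,4-dihydro-2H-chromene
Product: 19 (2R,3S)-3,5-bis(benzyloxy)-2-[3-(benzyloxy)-4-hydroxyphenyl]-3,4-dihydro-2H-chromen-7-ol
Conditions: Pd(PPh3)4 (5 mol%), morpholine, THF, rt
Reagents that add atoms: none
Why: Tsuji–Trost deallylation; Pd(0) ionises the aryl allyl ethers to π-allyl complexes, which morpholine captures, and benzyl ethers are untouched, so only the 7- and 4′-phenols should be freed.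

Step 15
Reactants: 19 (2R,3S)-3,5-bis(benzyloxy)-2-[3-(benzyloxy)-4-hydroxyphenyl]-3,4-dihydro-2H-chromen-7-ol; 20 3,4,5-tris(benzyloxy)benzoic acid
Product: 21 (2R,3S)-3,5-bis(benzyloxy)-2-{3-(benzyloxy)-4-[3,4,5-tris(benzyloxy)benzoyloxy]phenyl}-3,4-dihydro-2H-chromen-7-yl 3,4,5-tris(benzyloxy)benzoate
Conditions: 20 (2.5 equiv), DCC, DMAP, CH2Cl2, rt
Reagents that add atoms: none
Why: Steglich esterification; the two phenols are the only free hydroxyls, so both should be acylated through the acylpyridinium intermediate without touching a stereocentre.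

Step 16
Reactants: 21 (2R,3S)-3,5-bis(benzyloxy)-2-{3-(benzyloxy)-4-[3,4,5-tris(benzyloxy)benzoyloxy]phenyl}-3,4-dihydro-2H-chromen-7-yl 3,4,5-tris(benzyloxy)benzoate
Product: 22 catechin 7,4′-di-O-gallate, (2R,3S)-3,5-dihydroxy-2-[3-hydroxy-4-(3,4,5-trihydroxybenzoyloxy)phenyl]-3,4-dihydro-2H-chromen-7-yl 3,4,5-trihydroxybenzoate
Conditions: H2 (1 atm), Pd(OH)2/C, THF/EtOAc, rt; stopped when hydrogen uptake ends
Reagents that add atoms: none
Why: catalytic hydrogenolysis of nine O-benzyl groups; aryl esters and both stereocentres should be untouched, the cyclic benzylic C2–O1 bond cleaves far more slowly than benzyl ethers, and the neutral aprotic medium should limit migration of the 4′-galloyl group to the new 3′-OH.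

**Compound list**
1 | 2,4,6-trihydroxybenzaldehyde | O=Cc1c(O)cc(O)cc1O | starting material
2 | 2,6-dihydroxy-4-(prop-2-enyloxy)benzaldehyde | O=Cc1c(O)cc(OCC=C)cc1O | intermediate
3 | 2-(benzyloxy)-6-hydroxy-4-(prop-2-enyloxy)benzaldehyde | O=Cc1c(O)cc(OCC=C)cc1OCc1ccccc1 | intermediate
4 | 2-(benzyloxy)-4-(prop-2-enyloxy)-6-(triisopropylsilyloxy)benzaldehyde | O=Cc1c(O[Si](C(C)C)(C(C)C)C(C)C)cc(OCC=C)cc1OCc1ccccc1 | intermediate
5 | 1-(benzyloxy)-2-(2-methoxyethenyl)-5-(prop-2-enyloxy)-3-(triisopropylsilyloxy)benzene, E/Z mixture | COC=Cc1c(O[Si](C(C)C)(C(C)C)C(C)C)cc(OCC=C)cc1OCc1ccccc1 | intermediate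
6 | 2-[2-(benzyloxy)-4-(prop-2-enyloxy)-6-(triisopropylsilyloxy)phenyl]acetaldehyde | O=CCc1c(O[Si](C(C)C)(C(C)C)C(C)C)cc(OCC=C)cc1OCc1ccccc1 | intermediate
7 | 3,4-dihydroxybenzaldehyde | O=Cc1ccc(O)c(O)c1 | starting material
8 | 3-hydroxy-4-(prop-2-enyloxy)benzaldehyde | O=Cc1ccc(OCC=C)c(O)c1 | intermediate
9 | 3-(benzyloxy)-4-(prop-2-enyloxy)benzaldehyde | O=Cc1ccc(OCC=C)c(OCc2ccccc2)c1 | intermediate
10 | [3-(benzyloxy)-4-(prop-2-enyloxy)phenyl]methanol | OCc1ccc(OCC=C)c(OCc2ccccc2)c1 | intermediate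
11 | 2-(benzyloxy)-4-(bromomethyl)-1-(prop-2-enyloxy)benzene | BrCc1ccc(OCC=C)c(OCc2ccccc2)c1 | intermediate
12 | (1S,4S,5S)-4,7,7-trimethyl-6-thiabicyclo[3.2.1]octane (isothiocineole) | C[C@H]1CC[C@H]2C[C@@H]1SC2(C)C | starting material
13 | (1S,4S,5S)-6-{[3-(benzyloxy)-4-(prop-2-enyloxy)phenyl]methyl}-4,7,7-trimethyl-6-thiabicyclo[3.2.1]octan-6-ium trifluoromethanesulfonate, benzyl exo on sulfur | C[C@H]1CC[C@H]2C[C@@H]1[S@+](Cc1ccc(OCC=C)c(OCc3ccccc3)c1)C2(C)C.[O-]S(=O)(=O)C(F)(F)F | intermediate
14 | sulfonium ylide of 13 (carbanion at the benzylic carbon) | C[C@H]1CC[C@H]2C[C@@H]1[S@+]([CH-]c1ccc(OCC=C)c(OCc3ccccc3)c1)C2(C)C | intermediate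
15 | (2S,3S)-2-[3-(benzyloxy)-4-(prop-2-enyloxy)phenyl]-3-{[2-(benzyloxy)-4-(prop-2-enyloxy)-6-(triisopropylsilyloxy)phenyl]methyl}oxirane | O1[C@@H](c2ccc(OCC=C)c(OCc3ccccc3)c2)[C@@H]1Cc1c(O[Si](C(C)C)(C(C)C)C(C)C)cc(OCC=C)cc1OCc1ccccc1 | intermediate
16 | 3-(benzyloxy)-2-{[(2S,3S)-3-[3-(benzyloxy)-4-(prop-2-enyloxy)phenyl]oxiran-2-yl]methyl}-5-(prop-2-enyloxy)phenol | O1[C@@H](c2ccc(OCC=C)c(OCc3ccccc3)c2)[C@@H]1Cc1c(O)cc(OCC=C)cc1OCc1ccccc1 | intermediate
17 | (2R,3S)-5-(benzyloxy)-2-[3-(benzyloxy)-4-(prop-2-enyloxy)phenyl]-7-(prop-2-enyloxy)-3,4-dihydro-2H-chromen-3-ol | C=CCOc1cc(OCc2ccccc2)c2c(c1)O[C@H](c1ccc(OCC=C)c(OCc3ccccc3)c1)[C@@H](O)C2 | intermediate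
18 | (2R,3S)-3,5-bis(benzyloxy)-2-[3-(benzyloxy)-4-(prop-2-enyloxy)phenyl]-7-(prop-2-enyloxy)-3,4-dihydro-2H-chromene | C=CCOc1cc(OCc2ccccc2)c2c(c1)O[C@H](c1ccc(OCC=C)c(OCc3ccccc3)c1)[C@@H](OCc1ccccc1)C2 | intermediate
19 | (2R,3S)-3,5-bis(benzyloxy)-2-[3-(benzyloxy)-4-hydroxyphenyl]-3,4-dihydro-2H-chromen-7-ol | Oc1cc(OCc2ccccc2)c2c(c1)O[C@H](c1ccc(O)c(OCc3ccccc3)c1)[C@@H](OCc1ccccc1)C2 | intermediate
20 | 3,4,5-tris(benzyloxy)benzoic acid | OC(=O)c1cc(OCc2ccccc2)c(OCc2ccccc2)c(OCc2ccccc2)c1 | starting material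
21 | (2R,3S)-3,5-bis(benzyloxy)-2-{3-(benzyloxy)-4-[3,4,5-tris(benzyloxy)benzoyloxy]phenyl}-3,4-dihydro-2H-chromen-7-yl 3,4,5-tris(benzyloxy)benzoate | O=C(Oc1cc(OCc2ccccc2)c2c(c1)O[C@H](c1ccc(OC(=O)c3cc(OCc4ccccc4)c(OCc4ccccc4)c(OCc4ccccc4)c3)c(OCc3ccccc3)c1)[C@@H](OCc1ccccc1)C2)c1cc(OCc2ccccc2)c(OCc2ccccc2)c(OCc2ccccc2)c1 | intermediate
22 | catechin 7,4′-di-O-gallate | O=C(Oc1cc(O)c2c(c1)O[C@H](c1ccc(OC(=O)c3cc(O)c(O)c(O)c3)c(O)c1)[C@@H](O)C2)c1cc(O)c(O)c(O)c1 | target

**Step count and risks**

Total steps: 16. Longest linear sequence: 11 steps (steps 1–5 or steps 6–10, followed by steps 11–16).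

Step 11 is the most exposed step. The ylide may deprotonate the arylacetaldehyde instead of adding to it, which would lead to aldol self-condensation. Because the alkoxy-substituted ylide is less stabilised, the syn betaine may not revert fully, so trans selectivity and enantiomeric purity could erode. The ylide may also rearrange (Sommelet–Hauser or Stevens). The fallback builds the same epoxide by olefination and reagent-controlled epoxidation; it sets out from aldehydes 6 and 9 and returns at epoxide 15. Aldehyde 6 would be reduced with NaBH4 to 2-[2-(benzyloxy)-4-(prop-2-enyloxy)-6-(triisopropylsilyloxy)phenyl]ethanol F1. Mitsunobu reaction with 1-phenyl-1H-tetrazole-5-thiol would give 5-({2-[2-(benzyloxy)-4-(prop-2-enyloxy)-6-(triisopropylsilyloxy)phenyl]ethyl}sulfanyl)-1-phenyl-1H-tetrazole F2. Oxidation with ammonium molybdate and H2O2 would give the corresponding tetrazolyl sulfone F3. Julia–Kocienski olefination of F3 with the non-enolisable aldehyde 9 (KHMDS, DME, −60 °C) should give (E)-1-[3-(benzyloxy)-4-(prop-2-enyloxy)phenyl]-3-[2-(benzyloxy)-4-(prop-2-enyloxy)-6-(triisopropylsilyloxy)phenyl]prop-1-ene F4. Shi epoxidation of F4 with the L-fructose-derived ketone (Oxone, K2CO3 buffer, MeCN/dimethoxymethane, 0 °C) should then give 15; the trans-disubstituted styrenyl alkene reacts with the dioxirane much faster than the terminal allyl ethers.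

Step 12 may fail by attack of the phenol at C3 (5-exo) to give a dihydrobenzofuran, by acid-induced rearrangement of the electron-rich epoxide to a ketone, or by ionisation at C2 before ring closure, which would scramble that centre. The fallback avoids acid and closes the ring from a diol; it sets out from epoxide 15 and returns at flavanol 17. Halide-catalysed insertion of CO2 (Bu4NBr, CO2 under pressure, 80 °C) proceeds by double inversion at C2 and should give (4S,5S)-4-[3-(benzyloxy)-4-(prop-2-enyloxy)phenyl]-5-{[2-(benzyloxy)-4-(prop-2-enyloxy)-6-(triisopropylsilyloxy)phenyl]methyl}-1,3-dioxolan-2-one F5 with retention. TBAF followed by aqueous LiOH would give (1S,2S)-1-[3-(benzyloxy)-4-(prop-2-enyloxy)phenyl]-3-[2-(benzyloxy)-6-hydroxy-4-(prop-2-enyloxy)phenyl]propane-1,2-diol F6. Mitsunobu cyclisation of F6 (PPh3, DIAD, THF, 0 °C) activates the benzylic hydroxyl, which the phenol displaces with inversion at C2 to give 17.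

Step 5 may fail because the electron-rich arylacetaldehyde can condense with itself or alkylate another ring under acid, because some silyl ether may be lost, or because the aldehyde oxidises in air. The fallback reaches the aldehyde without aqueous acid; it sets out from aldehyde 4 (replacing steps 4 and 5) and returns at aldehyde 6. Corey–Chaykovsky methylenation of 4 with dimethylsulfonium methylide (Me3SI, KHMDS, THF, 0 °C) would give 2-[2-(benzyloxy)-4-(prop-2-enyloxy)-6-(triisopropylsilyloxy)phenyl]oxirane F7. Meinwald rearrangement of F7 with a catalytic Lewis acid (ZnBr2 or BF3·OEt2, CH2Cl2, −40 °C) should give 6 by opening to the benzylic cation and 1,2-hydride shift.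

**Further compounds**
F1 | step 11 | 2-[2-(benzyloxy)-4-(prop-2-enyloxy)-6-(triisopropylsilyloxy)phenyl]ethanol | OCCc1c(O[Si](C(C)C)(C(C)C)C(C)C)cc(OCC=C)cc1OCc1ccccc1
F2 | step 11 | 5-({2-[2-(benzyloxy)-4-(prop-2-enyloxy)-6-(triisopropylsilyloxy)phenyl]ethyl}sulfanyl)-1-phenyl-1H-tetrazole | c1ccccc1-n1nnnc1SCCc1c(O[Si](C(C)C)(C(C)C)C(C)C)cc(OCC=C)cc1OCc1ccccc1
F3 | step 11 | 5-({2-[2-(benzyloxy)-4-(prop-2-enyloxy)-6-(triisopropylsilyloxy)phenyl]ethyl}sulfonyl)-1-phenyl-1H-tetrazole | O=S(=O)(CCc1c(O[Si](C(C)C)(C(C)C)C(C)C)cc(OCC=C)cc1OCc1ccccc1)c1nnnn1-c1ccccc1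
F4 | step 11 | (E)-1-[3-(benzyloxy)-4-(prop-2-enyloxy)phenyl]-3-[2-(benzyloxy)-4-(prop-2-enyloxy)-6-(triisopropylsilyloxy)phenyl]prop-1-ene | C=CCOc1cc(OCc2ccccc2)c(C/C=C/c2ccc(OCC=C)c(OCc3ccccc3)c2)c(O[Si](C(C)C)(C(C)C)C(C)C)c1
F5 | step 12 | (4S,5S)-4-[3-(benzyloxy)-4-(prop-2-enyloxy)phenyl]-5-{[2-(benzyloxy)-4-(prop-2-enyloxy)-6-(triisopropylsilyloxy)phenyl]methyl}-1,3-dioxolan-2-one | O=C1O[C@@H](c2ccc(OCC=C)c(OCc3ccccc3)c2)[C@H](Cc2c(O[Si](C(C)C)(C(C)C)C(C)C)cc(OCC=C)cc2OCc2ccccc2)O1
F6 | step 12 | (1S,2S)-1-[3-(benzyloxy)-4-(prop-2-enyloxy)phenyl]-3-[2-(benzyloxy)-6-hydroxy-4-(prop-2-enyloxy)phenyl]propane-1,2-diol | O[C@@H](c1ccc(OCC=C)c(OCc2ccccc2)c1)[C@H](Cc1c(O)cc(OCC=C)cc1OCc1ccccc1)O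
F7 | step 5 | 2-[2-(benzyloxy)-4-(prop-2-enyloxy)-6-(triisopropylsilyloxy)phenyl]oxirane (racemic) | C1OC1c1c(O[Si](C(C)C)(C(C)C)C(C)C)cc(OCC=C)cc1OCc1ccccc1
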